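**Plan**

- Retrosynthesis: the hydroxyls of rings A, C and E are masked as methyl ethers, so eight O–CH3 bonds are the last to be cut in the forward direction.
- Rings B and D are each cut at C3–C4 and folded back into 2-pyranones (C1 = carbon bound to the oxygen toward ring A). This works because each of these rings has aryloxy at C1, hydroxyl at C3 and C5 and aryloxy at C4, the pattern a 4-aryloxy-6-(aryloxymethyl)-2-pyranone gives when its lactone carbon C2 is bonded to the exocyclic CH2.
- The bis-pyranone is cut at two CH2–OAr and two pyranone C4–OAr bonds. The pieces are 4-bromo-6-(bromomethyl)-2-pyranone (used twice, from triacetic acid lactone), 2,4,6-trimethoxyphenol (ring A), a hydroquinone monoether from syringaldehyde (ring C) and 3,4,5-trimethoxyphenol (ring E).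
- Forward: rings A, C and E are bought as arenes. Each pyranone is etherified at CH2Br (SN2) and then at C4 (addition–elimination), the two halves are joined at C4 of the second pyranone, rings B and D form together, and BBr3 frees the remaining hydroxyls.
- Stereochemistry: the target has no stereocentre and no stereogenic double bond. The only geometry on the way, the E enoates of the opened lactones (ester cis to the ketone arm), is inherited from the pyranone rings.

Key step: step 10

Remark: 2,4,6-trimethoxyphenol and 3,4,5-trimethoxyphenol are taken as purchasable.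

**Route**

Step 1
Reactants: 1 4-hydroxy-6-methyl-2H-pyran-2-one (triacetic acid lactone)
Product: 2 4-bromo-6-methyl-2H-pyran-2-one
Conditions: Bu4NBr, P2O5, toluene, 100 °C
Reagents that add atoms: tetrabutylammonium bromide, CCCC[N+](CCCC)(CCCC)CCCC.[Br-]
Why: P2O5 turns the C4 hydroxyl of the vinylogous acid into a phosphate leaving group that bromide replaces by addition–elimination, the established deoxybromination of 4-hydroxy-2-pyranones.

Step 2
Reactants: 2 4-bromo-6-methyl-2H-pyran-2-one
Product: 3 4-bromo-6-(bromomethyl)-2H-pyran-2-one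
Conditions: NBS, AIBN (cat.), PhCF3, 80 °C
Reagents that add atoms: N-bromosuccinimide, O=C1CCC(=O)N1Br
Why: Wohl–Ziegler radical bromination takes place at the C6 methyl group, whose radical is delocalised over the pyranone diene, as known for 6-methyl-2-pyranones, and the bromine at C4 makes the ring too electron-poor for ionic bromination at C3.

Step 3
Reactants: 4 syringaldehyde (4-hydroxy-3,5-dimethoxybenzaldehyde)
Product: 5 3,5-dimethoxy-4-(triisopropylsilyloxy)benzaldehyde
Conditions: TIPSCl, imidazole, DMAP (cat.), DMF, rt to 40 °C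
Reagents that add atoms: triisopropylsilyl chloride, CC(C)[Si](Cl)(C(C)C)C(C)C
Why: Imidazole-promoted O-silylation of the phenol; the triisopropylsilyl ether, flanked by two methoxy groups, is chosen because it should resist peracid and carbonate bases and fall to fluoride.

Step 4
Reactants: 5 3,5-dimethoxy-4-(triisopropylsilyloxy)benzaldehyde
Product: 7 3,5-dimethoxy-4-(triisopropylsilyloxy)phenol, via aryl formate 6 (not isolated)
Conditions: mCPBA, CH2Cl2, 0 °C to rt; then Et3N (cat.), MeOH, rt
Reagents that add atoms: meta-chloroperoxybenzoic acid, OOC(=O)c1cccc(Cl)c1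
Why: Baeyer–Villiger oxidation of an electron-rich benzaldehyde proceeds with aryl migration (para silyloxy donor) to the aryl formate, which amine-catalysed methanolysis cleaves without touching the silyl ether.

Step 5
Reactants: 3 4-bromo-6-(bromomethyl)-2H-pyran-2-one; 7 3,5-dimethoxy-4-(triisopropylsilyloxy)phenol
Product: 8 4-bromo-6-{[3,5-dimethoxy-4-(triisopropylsilyloxy)phenoxy]methyl}-2H-pyran-2-one
Conditions: K2CO3, acetone, 0 °C to rt
Reagents that add atoms: none
Why: Williamson ether synthesis: the unhindered phenoxide displaces the primary, pyranone-activated (allylic-type) bromide by SN2, which at 0 °C in acetone should be much faster than addition–elimination at the C4 bromide.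

Step 6
Reactants: 8 4-bromo-6-{[3,5-dimethoxy-4-(triisopropylsilyloxy)phenoxy]methyl}-2H-pyran-2-one; 9 2,4,6-trimethoxyphenol
Product: 10 6-{[3,5-dimethoxy-4-(triisopropylsilyloxy)phenoxy]methyl}-4-(2,4,6-trimethoxyphenoxy)-2H-pyran-2-one
Conditions: K2CO3, DMF, 50 °C
Reagents that add atoms: none
Why: Vinylogous acyl substitution (addition–elimination): the electron-rich phenoxide adds to C4 of the 4-bromo-2-pyranone, β to the lactone carbonyl, and bromide leaves, as known for 4-halo-2-pyranones and 4-halocoumarins.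

Step 7
Reactants: 10 6-{[3,5-dimethoxy-4-(triisopropylsilyloxy)phenoxy]methyl}-4-(2,4,6-trimethoxyphenoxy)-2H-pyran-2-one
Product: 11 6-[(4-hydroxy-3,5-dimethoxyphenoxy)methyl]-4-(2,4,6-trimethoxyphenoxy)-2H-pyran-2-one
Conditions: Bu4NF, AcOH, THF, 0 °C
Reagents that add atoms: none
Why: Fluoride-mediated desilylation driven by the Si–F bond, buffered with acetic acid so that no free phenoxide or fluoride base attacks the lactone or the C4 aryl ether.

Step 8
Reactants: 3 4-bromo-6-(bromomethyl)-2H-pyran-2-one; 12 3,4,5-trimethoxyphenol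
Product: 13 4-bromo-6-[(3,4,5-trimethoxyphenoxy)methyl]-2H-pyran-2-one
Conditions: K2CO3, acetone, 0 °C to rt
Reagents that add atoms: none
Why: Williamson ether synthesis by SN2 at the activated CH2Br group, chemoselective over C4 for the same reason as in step 5.

Step 9
Reactants: 11 6-[(4-hydroxy-3,5-dimethoxyphenoxy)methyl]-4-(2,4,6-trimethoxyphenoxy)-2H-pyran-2-one; 13 4-bromo-6-[(3,4,5-trimethoxyphenoxy)methyl]-2H-pyran-2-one
Product: 14 6-{[3,5-dimethoxy-4-({2-oxo-6-[(3,4,5-trimethoxyphenoxy)methyl]-2H-pyran-4-yl}oxy)phenoxy]methyl}-4-(2,4,6-trimethoxyphenoxy)-2H-pyran-2-one (bis-pyranone)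
Conditions: Cs2CO3, DMF, rt to 50 °C
Reagents that add atoms: none
Why: Vinylogous acyl substitution (addition–elimination) at C4 of the bromopyranone by the caesium phenoxide of 11, whose two ortho methoxy groups make it hindered but electron-rich, while the aryloxy-substituted pyranone of 11 lacks a comparably good leaving group and should stay intact.

Step 10
Reactants: 14 bis-pyranone
Product: 16 2-{4-[3,5-dihydroxy-4-(3,4,5-trimethoxyphenoxy)phenoxy]-3,5-dimethoxyphenoxy}-5-(2,4,6-trimethoxyphenoxy)benzene-1,3-diol, via ring-opened bis-enoate 15 (not isolated)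
Conditions: Mg(OMe)2 (excess), MeOH–THF, reflux, Ar; then 1 M HCl (work-up)
Reagents that add atoms: none
Why: Magnesium-bound methoxide adds to each lactone carbonyl (C2) and the ring opens to the magnesium dienolate of a methyl (2E)-3-aryloxy-5-oxohex-2-enoate, in which the ester stays cis to the ketone arm as it was in the ring. Proton exchange in methanol makes the C6 enolate available (its aryloxy group acidifies C6–H); this enolate acylates on carbon at the ester with loss of the methanol taken up in the opening, and the cyclohexenedione enolises at once to the resorcinol, so the step is the known base-induced pyranone-to-phloroglucinol ring transformation (lactone opening, then intramolecular Claisen condensation) run at two sites. Ring B and ring D are each closed in a 6-(enolendo)-exo-trig mode by the new C3–C4 bond. No stereocentre is formed; the only geometric need, ester and ketone arm on the same side of the C2=C3 bond, is built into the pyranone. The step needs attack at the lactone carbonyl and not addition–elimination at C4 (loss of aryloxide), and acylation on carbon and not on oxygen. Magnesium bound to the lactone carbonyl delivers methoxide to C2, the di-ortho-substituted aryloxy groups shield C4, the opened dienolate is too electron-rich for exchange at C3, and relactonisation is reversible whereas aromatisation to the magnesium resorcinolate is not.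

Step 11
Reactants: 16 pentamer with rings B and D as diols and rings A, C and E as methyl ethers
Product: 17 2-{4-[3,5-dihydroxy-4-(3,4,5-trihydroxyphenoxy)phenoxy]-3,5-dihydroxyphenoxy}-5-(2,4,6-trihydroxyphenoxy)benzene-1,3-diol (CNP0308003.0)
Conditions: BBr3 (excess), CH2Cl2, −78 °C to rt, Ar; then H2O
Reagents that add atoms: none
Why: Lewis acid ether cleavage: BBr3 coordinates each methoxy oxygen and bromide attacks the methyl carbon (SN2), whereas the diaryl ether bonds offer no sp3 carbon and survive, as in known demethylations of permethylated phlorotannins.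

**Compound list**

1 | 4-hydroxy-6-methyl-2H-pyran-2-one (triacetic acid lactone) | Cc1cc(O)cc(=O)o1 | starting material
2 | 4-bromo-6-methyl-2H-pyran-2-one | Cc1cc(Br)cc(=O)o1 | intermediate
3 | 4-bromo-6-(bromomethyl)-2H-pyran-2-one | BrCc1cc(Br)cc(=O)o1 | intermediate
4 | syringaldehyde | COc1cc(C=O)cc(OC)c1O | starting material
5 | 3,5-dimethoxy-4-(triisopropylsilyloxy)benzaldehyde | COc1cc(C=O)cc(OC)c1O[Si](C(C)C)(C(C)C)C(C)C | intermediate
6 | 3,5-dimethoxy-4-(triisopropylsilyloxy)phenyl formate | COc1cc(OC=O)cc(OC)c1O[Si](C(C)C)(C(C)C)C(C)C | intermediate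
7 | 3,5-dimethoxy-4-(triisopropylsilyloxy)phenol | COc1cc(O)cc(OC)c1O[Si](C(C)C)(C(C)C)C(C)C | intermediate
8 | 4-bromo-6-{[3,5-dimethoxy-4-(triisopropylsilyloxy)phenoxy]methyl}-2H-pyran-2-one | COc1cc(OCc2cc(Br)cc(=O)o2)cc(OC)c1O[Si](C(C)C)(C(C)C)C(C)C | intermediate
9 | 2,4,6-trimethoxyphenol | COc1cc(OC)c(O)c(OC)c1 | starting material
10 | 6-{[3,5-dimethoxy-4-(triisopropylsilyloxy)phenoxy]methyl}-4-(2,4,6-trimethoxyphenoxy)-2H-pyran-2-one | COc1cc(OC)c(Oc2cc(=O)oc(COc3cc(OC)c(O[Si](C(C)C)(C(C)C)C(C)C)c(OC)c3)c2)c(OC)c1 | intermediate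
11 | 6-[(4-hydroxy-3,5-dimethoxyphenoxy)methyl]-4-(2,4,6-trimethoxyphenoxy)-2H-pyran-2-one | COc1cc(OC)c(Oc2cc(=O)oc(COc3cc(OC)c(O)c(OC)c3)c2)c(OC)c1 | intermediate
12 | 3,4,5-trimethoxyphenol | COc1cc(O)cc(OC)c1OC | starting material
13 | 4-bromo-6-[(3,4,5-trimethoxyphenoxy)methyl]-2H-pyran-2-one | COc1cc(OCc2cc(Br)cc(=O)o2)cc(OC)c1OC | intermediate
14 | 6-{[3,5-dimethoxy-4-({2-oxo-6-[(3,4,5-trimethoxyphenoxy)methyl]-2H-pyran-4-yl}oxy)phenoxy]methyl}-4-(2,4,6-trimethoxyphenoxy)-2H-pyran-2-one (bis-pyranone) | COc1cc(OC)c(Oc2cc(=O)oc(COc3cc(OC)c(Oc4cc(=O)oc(COc5cc(OC)c(OC)c(OC)c5)c4)c(OC)c3)c2)c(OC)c1 | intermediate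
15 | methyl (2E)-6-[4-({(2E)-1-methoxy-1,5-dioxo-6-(3,4,5-trimethoxyphenoxy)hex-2-en-3-yl}oxy)-3,5-dimethoxyphenoxy]-5-oxo-3-(2,4,6-trimethoxyphenoxy)hex-2-enoate (ring-opened bis-enoate) | COc1cc(OC)c(O/C(=C/C(=O)OC)CC(=O)COc2cc(OC)c(O/C(=C/C(=O)OC)CC(=O)COc3cc(OC)c(OC)c(OC)c3)c(OC)c2)c(OC)c1 | intermediate
16 | 2-{4-[3,5-dihydroxy-4-(3,4,5-trimethoxyphenoxy)phenoxy]-3,5-dimethoxyphenoxy}-5-(2,4,6-trimethoxyphenoxy)benzene-1,3-diol | COc1cc(OC)c(Oc2cc(O)c(Oc3cc(OC)c(Oc4cc(O)c(Oc5cc(OC)c(OC)c(OC)c5)c(O)c4)c(OC)c3)c(O)c2)c(OC)c1 | intermediate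
17 | 2-{4-[3,5-dihydroxy-4-(3,4,5-trihydroxyphenoxy)phenoxy]-3,5-dihydroxyphenoxy}-5-(2,4,6-trihydroxyphenoxy)benzene-1,3-diol | Oc1cc(O)c(Oc2cc(O)c(Oc3cc(O)c(Oc4cc(O)c(Oc5cc(O)c(O)c(O)c5)c(O)c4)c(O)c3)c(O)c2)c(O)c1 | target

**Step count and risks**

Total step count: 11.
Longest linear sequence: 8 steps (1, 2, 5, 6, 7, 9, 10, 11 from compound 1; the branch 3, 4 from compound 4 joins at step 5 and gives the same length).

Steps most likely to fail:

Step 10. Process at risk: methoxide may exchange the C4 aryloxy groups before the lactones open, or one ring may close while the other half-opened chain decays, and both errors are compounded when two sites must react in one molecule. Fallback (one ring at a time): it sets out from 10. Mg(OMe)2 in refluxing MeOH opens its single lactone to the mono-enoate F1, which closes to the silylated ring B diol F2 (the silyl ether, shielded by two ortho methoxy groups, is expected to hold). MeI and K2CO3 in acetone cap both new hydroxyls to give the ring B dimethyl ether F3, and Bu4NF/AcOH releases the trimer phenol F4. This phenol and 13 (Cs2CO3, DMF) give the tetra-aryl mono-pyranone F5. A second Mg(OMe)2 treatment passes through the enoate F6 to the ring D diol F7. BBr3 then cleaves ten methyl ethers and the fallback comes back to the route at 17.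

Step 8 (its twin, step 5, shares the risk). Process at risk: the phenoxide may add–eliminate at C4 in competition with SN2 at CH2Br, giving the regioisomeric ether and doubly substituted material. Fallback (pyranone built around the ether): it sets out from 12. Alkylation with 2-chloro-N-methoxy-N-methylacetamide (K2CO3, DMF) gives the aryloxyacetamide F8. The lithium dienolate of 2,2,6-trimethyl-4H-1,3-dioxin-4-one (LiN(iPr)2, THF, −78 °C) is acylated by it to the keto-dioxinone F9. Heating in toluene at 110 °C expels acetone and the acylketene lactonises to the 4-hydroxy-pyranone F10. Bu4NBr/P2O5 as in step 1 then gives 13, where the route is rejoined.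

Step 9. Process at risk: slow addition of the hindered phenoxide of 11 to C4 of 13, so that base-induced opening or aryloxide exchange at the pyranone it already carries overtakes the coupling of two advanced fragments. Fallback (linear growth from the ring E end, formyl as latent hydroxyl): it sets out from 13 and 4. Syringaldehyde 4, used in excess (K2CO3, DMF, 60 °C), adds to C4 of 13 to give the pyranonyl aryl aldehyde F11. mCPBA converts it to the aryl formate F12, and acid methanolysis (HCl cat., MeOH) gives the phenol F13. SN2 alkylation with 3 (K2CO3, acetone) gives the bromo-bis-pyranone F14. Compound 9 (K2CO3, DMF) then displaces the C4 bromide and the fallback comes back to the route at 14.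

**Further compounds**

F1 | step 10 | methyl (2E)-6-[3,5-dimethoxy-4-(triisopropylsilyloxy)phenoxy]-5-oxo-3-(2,4,6-trimethoxyphenoxy)hex-2-enoate (mono-enoate) | COc1cc(OC)c(O/C(=C/C(=O)OC)CC(=O)COc2cc(OC)c(O[Si](C(C)C)(C(C)C)C(C)C)c(OC)c2)c(OC)c1
F2 | step 10 | 2-[3,5-dimethoxy-4-(triisopropylsilyloxy)phenoxy]-5-(2,4,6-trimethoxyphenoxy)benzene-1,3-diol (silylated ring B diol) | COc1cc(OC)c(Oc2cc(O)c(Oc3cc(OC)c(O[Si](C(C)C)(C(C)C)C(C)C)c(OC)c3)c(O)c2)c(OC)c1
F3 | step 10 | {4-[2,6-dimethoxy-4-(2,4,6-trimethoxyphenoxy)phenoxy]-2,6-dimethoxyphenoxy}triisopropylsilane (ring B dimethyl ether) | COc1cc(OC)c(Oc2cc(OC)c(Oc3cc(OC)c(O[Si](C(C)C)(C(C)C)C(C)C)c(OC)c3)c(OC)c2)c(OC)c1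
F4 | step 10 | 4-[2,6-dimethoxy-4-(2,4,6-trimethoxyphenoxy)phenoxy]-2,6-dimethoxyphenol (trimer phenol) | COc1cc(OC)c(Oc2cc(OC)c(Oc3cc(OC)c(O)c(OC)c3)c(OC)c2)c(OC)c1
F5 | step 10 | 4-{4-[2,6-dimethoxy-4-(2,4,6-trimethoxyphenoxy)phenoxy]-2,6-dimethoxyphenoxy}-6-[(3,4,5-trimethoxyphenoxy)methyl]-2H-pyran-2-one (tetra-aryl mono-pyranone) | COc1cc(OC)c(Oc2cc(OC)c(Oc3cc(OC)c(Oc4cc(=O)oc(COc5cc(OC)c(OC)c(OC)c5)c4)c(OC)c3)c(OC)c2)c(OC)c1
F6 | step 10 | methyl (2E)-3-{4-[2,6-dimethoxy-4-(2,4,6-trimethoxyphenoxy)phenoxy]-2,6-dimethoxyphenoxy}-5-oxo-6-(3,4,5-trimethoxyphenoxy)hex-2-enoate (enoate) | COc1cc(OC)c(Oc2cc(OC)c(Oc3cc(OC)c(O/C(=C/C(=O)OC)CC(=O)COc4cc(OC)c(OC)c(OC)c4)c(OC)c3)c(OC)c2)c(OC)c1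
F7 | step 10 | 5-{4-[2,6-dimethoxy-4-(2,4,6-trimethoxyphenoxy)phenoxy]-2,6-dimethoxyphenoxy}-2-(3,4,5-trimethoxyphenoxy)benzene-1,3-diol (ring D diol) | COc1cc(OC)c(Oc2cc(OC)c(Oc3cc(OC)c(Oc4cc(O)c(Oc5cc(OC)c(OC)c(OC)c5)c(O)c4)c(OC)c3)c(OC)c2)c(OC)c1
F8 | step 8 | N-methoxy-N-methyl-2-(3,4,5-trimethoxyphenoxy)acetamide (aryloxyacetamide) | COc1cc(OCC(=O)N(C)OC)cc(OC)c1OC
F9 | step 8 | 2,2-dimethyl-6-[2-oxo-3-(3,4,5-trimethoxyphenoxy)propyl]-4H-1,3-dioxin-4-one (keto-dioxinone) | COc1cc(OCC(=O)CC2=CC(=O)OC(C)(C)O2)cc(OC)c1OC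
F10 | step 8 | 4-hydroxy-6-[(3,4,5-trimethoxyphenoxy)methyl]-2H-pyran-2-one (4-hydroxy-pyranone) | COc1cc(OCc2cc(O)cc(=O)o2)cc(OC)c1OC
F11 | step 9 | 3,5-dimethoxy-4-({2-oxo-6-[(3,4,5-trimethoxyphenoxy)methyl]-2H-pyran-4-yl}oxy)benzaldehyde (pyranonyl aryl aldehyde) | COc1cc(C=O)cc(OC)c1Oc2cc(=O)oc(COc3cc(OC)c(OC)c(OC)c3)c2
F12 | step 9 | 3,5-dimethoxy-4-({2-oxo-6-[(3,4,5-trimethoxyphenoxy)methyl]-2H-pyran-4-yl}oxy)phenyl formate (aryl formate) | COc1cc(OC=O)cc(OC)c1Oc2cc(=O)oc(COc3cc(OC)c(OC)c(OC)c3)c2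
F13 | step 9 | 4-(4-hydroxy-2,6-dimethoxyphenoxy)-6-[(3,4,5-trimethoxyphenoxy)methyl]-2H-pyran-2-one (phenol) | COc1cc(O)cc(OC)c1Oc2cc(=O)oc(COc3cc(OC)c(OC)c(OC)c3)c2
F14 | step 9 | 4-bromo-6-{[3,5-dimethoxy-4-({2-oxo-6-[(3,4,5-trimethoxyphenoxy)methyl]-2H-pyran-4-yl}oxy)phenoxy]methyl}-2H-pyran-2-one (bromo-bis-pyranone) | COc1cc(OCc2cc(Br)cc(=O)o2)cc(OC)c1Oc3cc(=O)oc(COc4cc(OC)c(OC)c(OC)c4)c3
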